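## Retrosynthetic overview
- The target comes from its tris-TBS ether by desilylation. That ether comes from its C8 epimer by equilibration of the one epimerisable centre.
- The only ring, the cyclopentenone, is formed once. A Piancatelli rearrangement (conrotatory 4π electrocyclisation) of a 3-bromo-5-octadienyl-2-furylcarbinol makes C8–C12 and installs the C12 hydroxyl.
- The furylcarbinol (C8–C9 bond) comes from a 3-bromo-2-furyllithium and an aldehyde carrying C1–C8.
- The aldehyde comes from L-arabinose. Sugar C2, C3 and C4 become C7, C6 and C5, and sugar C5 is extended by a Giese addition to methyl acrylate.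
- The furan comes from 2,3-dibromofuran and (2Z,5Z)-1-bromoocta-2,5-diene, which is made from propargyl alcohol and 1-bromopent-2-yne.

Numbering used in names is prostanoid: C1 is the ester carbon, C5–C7 carry the triol, C8 to C12 form the ring, and C13–C20 are the dienyl chain.

Assumption: a 5-alkyl-2-furylcarbinol rearranges like the parent series, so the new C12–OH ends up trans to the C8 substituent. The target has them cis, so C8 is corrected afterwards by equilibration.

## Route

Step 1
Reactants: 1 L-arabinose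
Product: 2 methyl L-arabinofuranoside (α/β mixture)
Conditions: HCl (cat.), MeOH, rt, 5 h; neutralise with basic resin
Reagents that add atoms: methanol, CO
Why: Kinetically controlled Fischer glycosidation gives mainly the furanosides, which mask C1 and tie up O4 while leaving the three arabinose stereocentres untouched.

Step 2
Reactants: 2 methyl L-arabinofuranoside
Product: 3 methyl 5-deoxy-5-iodo-L-arabinofuranoside (α/β)
Conditions: I2, PPh3, imidazole, THF, 65 °C
Reagents that add atoms: iodine, II
Why: Garegg–Samuelsson (Appel-type) iodination is selective for the single primary hydroxyl of the unprotected furanoside, and no stereocentre is involved.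

Step 3
Reactants: 3 methyl 5-deoxy-5-iodo-L-arabinofuranoside; 4 methyl acrylate (8 equiv)
Product: 5 methyl 4-[(L-arabino)-3,4-dihydroxy-5-methoxyoxolan-2-yl]butanoate (α/β)
Conditions: Bu3SnH (slow addition), AIBN (cat.), PhH, 80 °C
Reagents that add atoms: none
Why: Giese radical conjugate addition of the primary C5 radical to the acrylate adds C3–C1 in one operation, tolerates the free hydroxyls, and leaves the adjacent ring stereocentre unchanged because the radical is not on it.

Step 4
Reactants: 5 Giese ester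
Product: 7 methyl (5S,6S,7R)-5,6,7-tris(tert-butyldimethylsilyloxy)-7-(1,3-dithian-2-yl)heptanoate, via dithiane triol 6 (not isolated)
Conditions: HS(CH2)3SH, BF3·OEt2 (cat.), CH2Cl2, 0 °C; 2,6-lutidine, evaporate MeOH; then TBSOTf, 2,6-lutidine, CH2Cl2, 0 °C → rt
Reagents that add atoms: propane-1,3-dithiol, SCCCS; tert-butyldimethylsilyl triflate, CC(C)(C)[Si](C)(C)OS(=O)(=O)C(F)(F)F
Why: Lewis-acid transthioacetalisation opens the reactive furanoside to the acyclic dithiane, and immediate persilylation caps the freed C5–OH before it can lactonise onto the ester, with all C–O stereocentres retained.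

Step 5
Reactants: 7 tris-TBS dithiane
Product: 8 methyl (5S,6S,7R)-5,6,7-tris(tert-butyldimethylsilyloxy)-8-oxooctanoate
Conditions: MeI, CaCO3, MeCN/H2O 9:1, 40 °C
Reagents that add atoms: water, O
Why: Alkylative dithiane hydrolysis under buffered, near-neutral conditions frees the aldehyde without touching the TBS ethers or the ester and without epimerising the α-silyloxy centre.

Step 6
Reactants: 9 propargyl alcohol; 10 1-bromopent-2-yne
Product: 11 octa-2,5-diyn-1-ol
Conditions: CuI, NaI, K2CO3, DMF, rt
Reagents that add atoms: none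
Why: Copper-mediated coupling of a terminal alkyne with a propargylic halide is the standard way to build a skipped diyne and needs no protection of the alcohol.

Step 7
Reactants: 11 octa-2,5-diyn-1-ol
Product: 12 (2Z,5Z)-octa-2,5-dien-1-ol
Conditions: H2 (1 atm), P-2 Ni [Ni(OAc)2, NaBH4, both cat.], ethylenediamine, EtOH, rt
Reagents that add atoms: none
Why: Brown P-2 nickel syn-semihydrogenation converts both alkynes into Z-alkenes and stops cleanly at the skipped diene.

Step 8
Reactants: 12 (2Z,5Z)-octa-2,5-dien-1-ol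
Product: 13 (2Z,5Z)-1-bromoocta-2,5-diene
Conditions: CBr4, PPh3, CH2Cl2, −20 °C, used without storage
Reagents that add atoms: carbon tetrabromide, BrC(Br)(Br)Br
Why: The Appel reaction at low temperature gives the primary allylic bromide by SN2 without Z→E isomerisation or allylic transposition.

Step 9
Reactants: 14 2,3-dibromofuran; 13 (2Z,5Z)-1-bromoocta-2,5-diene
Product: 16 2,3-dibromo-5-[(2Z,5Z)-octa-2,5-dien-1-yl]furan, via 4,5-dibromo-2-furyllithium 15 (not isolated)
Conditions: LDA, THF, −78 °C; then 13, −78 → 0 °C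
Reagents that add atoms: none
Why: LDA removes the only α-proton (C5–H) of the furan without halogen–metal exchange, and the furyllithium displaces the reactive allylic bromide by SN2.

Step 10
Reactants: 16 dibromofuran; 8 aldehyde
Product: 18 methyl (5S,6S,7S,8RS)-8-{3-bromo-5-[(2Z,5Z)-octa-2,5-dien-1-yl]furan-2-yl}-8-hydroxy-5,6,7-tris(tert-butyldimethylsilyloxy)octanoate, via 3-bromo-2-furyllithium reagent 17 (not isolated)
Conditions: n-BuLi (1.0 equiv), Et2O/THF, −78 °C, 20 min; then 8, −78 °C; AcOH quench at −78 °C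
Reagents that add atoms: none
Why: Bromine–lithium exchange is selective for the α-bromine, and 1,2-addition to the aldehyde at −78 °C outruns attack on the methyl ester. The C8 carbinol mixture does not matter because this centre is ionised in the next step.

Step 11
Reactants: 18 furylcarbinol
Product: 20 methyl (5S,6S,7S)-7-{(1S,5S)-3-bromo-5-hydroxy-5-[(2Z,5Z)-octa-2,5-dien-1-yl]-2-oxocyclopent-3-en-1-yl}-5,6,7-tris(tert-butyldimethylsilyloxy)heptanoate (8S,12S; C12–OH trans to the C8 chain), via hydroxypentadienyl cation 19 (not isolated)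
Conditions: Dy(OTf)3 (10 mol %), TFA (5 mol %), t-BuOH/H2O 5:1, 80 °C; chromatographic removal of the minor 12R diastereomer
Reagents that add atoms: water, O
Why: In this Piancatelli rearrangement, ionisation, water capture at the alkylated furan carbon and ring opening give cation 19. Its conrotatory 4π closure, with the C7 chain and the C12–OH both outside, puts OH and chain trans. C12 bonds to the face of the C8=C9 enol anti to the allylic C7–O bond in the A1,3-minimised H-eclipsed conformer (the same face the inside-alkoxy model predicts), which sets 12S from the arabinose-derived C7.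

Step 12
Reactants: 20 kinetic (8S,12S) cyclopentenone
Product: 21 methyl (5S,6S,7S)-7-{(1R,5S)-3-bromo-5-hydroxy-5-[(2Z,5Z)-octa-2,5-dien-1-yl]-2-oxocyclopent-3-en-1-yl}-5,6,7-tris(tert-butyldimethylsilyloxy)heptanoate (8R,12S; the two carbon chains trans)
Conditions: Et3N (0.5 equiv), CH2Cl2, 23 °C, to equilibrium; chromatograph and recycle 20
Reagents that add atoms: none
Why: Base-mediated epimerisation through the dienol(ate) equilibrates only the acidic C8–H. It moves the very bulky C8 branch trans to the octadienyl chain and cis to the smaller OH, and silyloxide and hydroxide are poor E1cB leaving groups under a weak amine base.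

Step 13
Reactants: 21 (8R,12S) tris-TBS ether
Product: 22 target CNP0143456.1, methyl (5S,6S,7S)-7-{(1R,5S)-3-bromo-5-hydroxy-5-[(2Z,5Z)-octa-2,5-dien-1-yl]-2-oxocyclopent-3-en-1-yl}-5,6,7-trihydroxyheptanoate
Conditions: HF·pyridine, extra pyridine, THF, 0 °C → rt; NaHCO3 work-up
Reagents that add atoms: none
Why: Buffered fluoride desilylation removes the three secondary TBS groups under mildly acidic conditions, so it avoids β-elimination, retro-aldol cleavage, C8 scrambling and most δ-lactonisation.

## Compound list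
1 | L-arabinose | O=C[C@H](O)[C@@H](O)[C@@H](O)CO | starting material
2 | methyl L-arabinofuranoside (α/β) | COC1[C@H](O)[C@@H](O)[C@H](CO)O1 | intermediate
3 | methyl 5-deoxy-5-iodo-L-arabinofuranoside (α/β) | COC1[C@H](O)[C@@H](O)[C@H](CI)O1 | intermediate
4 | methyl acrylate | C=CC(=O)OC | starting material
5 | methyl 4-[(L-arabino)-3,4-dihydroxy-5-methoxyoxolan-2-yl]butanoate (α/β) | COC1[C@H](O)[C@@H](O)[C@H](CCCC(=O)OC)O1 | intermediate
6 | methyl (5S,6S,7R)-7-(1,3-dithian-2-yl)-5,6,7-trihydroxyheptanoate (not isolated) | S1CCCSC1[C@H](O)[C@@H](O)[C@@H](O)CCCC(=O)OC | intermediate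
7 | tris-TBS dithiane | S1CCCSC1[C@H](O[Si](C)(C)C(C)(C)C)[C@@H](O[Si](C)(C)C(C)(C)C)[C@@H](O[Si](C)(C)C(C)(C)C)CCCC(=O)OC | intermediate
8 | methyl (5S,6S,7R)-5,6,7-tris(TBSO)-8-oxooctanoate | O=C[C@H](O[Si](C)(C)C(C)(C)C)[C@@H](O[Si](C)(C)C(C)(C)C)[C@@H](O[Si](C)(C)C(C)(C)C)CCCC(=O)OC | intermediate
9 | propargyl alcohol | C#CCO | starting material
10 | 1-bromopent-2-yne | CCC#CCBr | starting material
11 | octa-2,5-diyn-1-ol | CCC#CCC#CCO | intermediate
12 | (2Z,5Z)-octa-2,5-dien-1-ol | CC/C=C\C/C=C\CO | intermediate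
13 | (2Z,5Z)-1-bromoocta-2,5-diene | CC/C=C\C/C=C\CBr | intermediate
14 | 2,3-dibromofuran | Brc1ccoc1Br | starting material
15 | 4,5-dibromo-2-furyllithium (not isolated) | [Li]c1cc(Br)c(Br)o1 | intermediate
16 | 2,3-dibromo-5-[(2Z,5Z)-octa-2,5-dien-1-yl]furan | CC/C=C\C/C=C\Cc1cc(Br)c(Br)o1 | intermediate
17 | 3-bromo-5-[(2Z,5Z)-octa-2,5-dien-1-yl]-2-furyllithium (not isolated) | CC/C=C\C/C=C\Cc1cc(Br)c([Li])o1 | intermediate
18 | furylcarbinol (C8 epimers) | CC/C=C\C/C=C\Cc1cc(Br)c(o1)C(O)[C@H](O[Si](C)(C)C(C)(C)C)[C@@H](O[Si](C)(C)C(C)(C)C)[C@@H](O[Si](C)(C)C(C)(C)C)CCCC(=O)OC | intermediate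
19 | ring-opened hydroxypentadienyl cation (not isolated) | CC/C=C\C/C=C\CC(=[OH+])/C=C(Br)\C(O)=C\[C@H](O[Si](C)(C)C(C)(C)C)[C@@H](O[Si](C)(C)C(C)(C)C)[C@@H](O[Si](C)(C)C(C)(C)C)CCCC(=O)OC | intermediate
20 | kinetic (8S,12S) cyclopentenone, tris-TBS | CC/C=C\C/C=C\C[C@@]1(O)C=C(Br)C(=O)[C@H]1[C@H](O[Si](C)(C)C(C)(C)C)[C@@H](O[Si](C)(C)C(C)(C)C)[C@@H](O[Si](C)(C)C(C)(C)C)CCCC(=O)OC | intermediate
21 | (8R,12S) cyclopentenone, tris-TBS | CC/C=C\C/C=C\C[C@@]1(O)C=C(Br)C(=O)[C@@H]1[C@H](O[Si](C)(C)C(C)(C)C)[C@@H](O[Si](C)(C)C(C)(C)C)[C@@H](O[Si](C)(C)C(C)(C)C)CCCC(=O)OC | intermediate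
22 | CNP0143456.1 | CC/C=C\C/C=C\C[C@@]1(O)C=C(Br)C(=O)[C@@H]1[C@H](O)[C@@H](O)[C@@H](O)CCCC(=O)OC | target

## Step count and risks
Total steps: 13. Longest linear sequence: 9 (steps 1–5 and 10–13). The side-chain branch (steps 6–9) joins at step 10.

**Step 11 (Piancatelli rearrangement).** This is the most likely failure. The 3-bromo substituent and the α-silyloxy group both retard ionisation, a 1,2-hydride shift from C7 can compete, and the 12S/12R ratio may be modest.

The fallback sets out from 13 and 8 and returns at 20. It runs the rearrangement on the more electron-rich bromine-free furan and installs the halogen afterwards.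
- Furan is lithiated with n-BuLi and alkylated with 13 to give 2-[(2Z,5Z)-octa-2,5-dien-1-yl]furan F1.
- Lithiation of F1 at its free α-position and addition to 8 gives the debromo furylcarbinol F2.
- F2 rearranges under the same aqueous Lewis-acid conditions to the debromo cyclopentenone F3.
- Nucleophilic epoxidation (t-BuOOH, Triton B, 0 °C) attacks only the enone and not the skipped diene, giving the 10,11-epoxy ketone F4.
- LiBr/AcOH opens F4 at C10 to the bromohydrin F5, which loses water (MsCl, Et3N if needed) to give 20.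

**Step 12 (C8 equilibration).** The dienolate can expel the C7 silyloxide or the C12 hydroxide, and the equilibrium ratio is unproven.

The fallback sets out from 20 and returns at 22. Compound 20 is desilylated first (HF·pyridine) to the 8-epi natural product F6. F6 is then equilibrated in THF/pH 7.5 phosphate buffer. All potential leaving groups are now hydroxide, a C7–OH/C12–OH hydrogen bond favours the cis arrangement, and the natural isomer is the expected thermodynamic sink.

**Step 4 (ring opening and silylation).** The δ-hydroxy ester 6 can lactonise under the Lewis acid before it is silylated.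

The fallback sets out from 5 and returns at 7. It makes the lactone on purpose.
- Propane-1,3-dithiol/BF3·OEt2 followed by catalytic TsOH in toluene drives 5 fully to the dithianyl δ-lactone diol F7.
- TBSOTf/2,6-lutidine gives the bis-TBS lactone F8.
- K2CO3/MeOH opens F8 to the C5-hydroxy methyl ester F9.
- F9 is silylated at once with TBSOTf to 7. Any silyl migration during the methanolysis is harmless because the product is persilylated.

## Further compounds
F1 | step 11 | 2-[(2Z,5Z)-octa-2,5-dien-1-yl]furan | CC/C=C\C/C=C\Cc1ccco1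
F2 | step 11 | debromo furylcarbinol (C8 epimers) | CC/C=C\C/C=C\Cc1ccc(o1)C(O)[C@H](O[Si](C)(C)C(C)(C)C)[C@@H](O[Si](C)(C)C(C)(C)C)[C@@H](O[Si](C)(C)C(C)(C)C)CCCC(=O)OC
F3 | step 11 | debromo (8S,12R) cyclopentenone, tris-TBS | CC/C=C\C/C=C\C[C@@]1(O)C=CC(=O)[C@H]1[C@H](O[Si](C)(C)C(C)(C)C)[C@@H](O[Si](C)(C)C(C)(C)C)[C@@H](O[Si](C)(C)C(C)(C)C)CCCC(=O)OC
F4 | step 11 | 10,11-epoxy ketone (epoxide configuration not relevant) | CC/C=C\C/C=C\C[C@@]1(O)C2OC2C(=O)[C@H]1[C@H](O[Si](C)(C)C(C)(C)C)[C@@H](O[Si](C)(C)C(C)(C)C)[C@@H](O[Si](C)(C)C(C)(C)C)CCCC(=O)OC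
F5 | step 11 | 10-bromo-11-hydroxy ketone (bromohydrin) | CC/C=C\C/C=C\C[C@@]1(O)C(O)C(Br)C(=O)[C@H]1[C@H](O[Si](C)(C)C(C)(C)C)[C@@H](O[Si](C)(C)C(C)(C)C)[C@@H](O[Si](C)(C)C(C)(C)C)CCCC(=O)OC
F6 | step 12 | 8-epi-CNP0143456.1 | CC/C=C\C/C=C\C[C@@]1(O)C=C(Br)C(=O)[C@H]1[C@H](O)[C@@H](O)[C@@H](O)CCCC(=O)OC
F7 | step 4 | dithianyl δ-lactone diol | S1CCCSC1[C@H](O)[C@@H](O)[C@@H]2CCCC(=O)O2
F8 | step 4 | bis-TBS dithianyl δ-lactone | S1CCCSC1[C@H](O[Si](C)(C)C(C)(C)C)[C@@H](O[Si](C)(C)C(C)(C)C)[C@@H]2CCCC(=O)O2
F9 | step 4 | C5-hydroxy-6,7-bis-TBS dithianyl methyl ester | S1CCCSC1[C@H](O[Si](C)(C)C(C)(C)C)[C@@H](O[Si](C)(C)C(C)(C)C)[C@@H](O)CCCC(=O)OC
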